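Atom labels used throughout: C7–C9 belong to the furofuran arm on ring B, C7'–C9' to the arm on ring C, and C7''–C9'' to the propane chain carrying ring A. Compound numbers are those of the steps below.

## The problem

Target 26 is the (7R,8S,7'R,8'S) enantiomer of the pinoresinol skeleton, an exo,exo-2,6-diaryl-3,7-dioxabicyclo[3.3.0]octane, whose ring B phenol oxygen is bonded to C8'' of an erythro (7''R,8''S) 1-arylpropane-1,3-diol chain carrying ring A. The two tetrahydrofurans share the C8–C8' bond and are cis-fused, so C8 and C8' decide the shape of the bicycle; once they are fixed, C7 and C7' can be set from them, because each aryl group goes to the convex face when its benzylic C–O bond forms. Those benzylic ethers are para to oxygen on rings B and C, ionise under Brønsted or Lewis acid (leading to the exo,endo isomer or to aryltetralins) and are open to hydrogenolysis, so every step after ring formation must be neutral or basic. C7'' and C8'' are separated from the core by ring B and an ether oxygen; no relay from the core is possible, and they must be set by a reagent whose absolute sense is matched to the core. Before etherification the core is C2-symmetric and rings B and C are interchangeable, so the real task is to address one of two equivalent phenols; this is solved by giving the two rings different protecting groups from the first step. Further weak points are the para-hydroxybenzyl alcohol at C7'' (quinone methide formation, acid), the α-aryloxy-β-hydroxy carbonyl stage of the side chain (retro-aldol, elimination) and the free phenols (oxidation). The feature that opens the molecule is the chain C9–C8–C8'–C9' with C7 (ring B) on C8 and C7' (ring C) on C8'. It has the skeleton and oxidation pattern of a 5-alkoxybutenolide (C9' carbonyl, C8'=C8 alkene, C9 acetal) that has taken up an aroyl anion at C8 and an aryl aldehyde at C8'.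

## Retrosynthesis

**Unmasking (26 ⇒ 25 ⇒ 24).** The two aryl O–Si bonds and the C7'' O–Si bond of 25 are cut by fluoride, and before that the exocyclic C9''–N bond of imide 24 is cut reductively. Both phenols carry the same silyl type so that one buffered operation ends the synthesis; benzyl ethers would demand hydrogenolysis beside four benzylic C–O bonds. Compound 24 is no simpler in skeleton, but it carries the auxiliary that accounts for C7'' and C8''. The forward steps need only leave the furofuran and two benzylic stereocentres untouched.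

**C7''–C8'' (24 ⇒ 23 + 5).** Cutting between the two side-chain stereocentres is preferred over two neighbours. An O–C8'' cut at a stereogenic carbon would mean etherifying a hindered phenol at a secondary carbinol flanked by two oxygenated carbons, where elimination is likely. A C7''–O cut would mean hydrating a quinone methide, which is not diastereoselective without a tether. The chosen cut removes ring A and both stereocentres at once and leaves imide 23 plus aldehyde 5, which the core synthesis already requires. Erythro in this series is the anti relationship of OH and OAr along C7''–C8''–C9''. The forward reaction must therefore be an anti-selective glycolate aldol under conditions that do not ionise the core; a magnesium-catalysed soft-enolisation aldol of an oxazolidinone imide meets both demands.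

**O–C8'' at the methylene stage (23 ⇒ 18 + 22; 22 ⇒ 19 + 20; 18 ⇒ 17).** With C8'' still a CH2 group, the aryl ether bond is an unhindered SN2 displacement on an α-bromo imide with no stereocentre at stake. The precursors are phenol 18 and bromoacetyl imide 22, the latter made in one step from oxazolidinone 19 and bromoacetyl bromide 20. Phenol 18 comes from allyl ether 17. The forward steps ask for a base mild enough to spare the imide and the aryl silyl ether, and for a deallylation that is neutral.

**C7–O and C7'–O (17 ⇒ 15).** Cutting both benzylic ether bonds opens the bicycle to tetrol 15. This is preferred to cutting the O–C9 and O–C9' bonds, which would need defined C7 and C7' carbinols and activation of primary alcohols. With the benzylic bonds made last, the carbinol configurations are irrelevant, since both centres pass through para-oxygen-stabilised cations. The closure has to be run under kinetic control: the exo,endo isomer is close in energy to the exo,exo isomer, so the selectivity rests on the faster capture of each cation with its aryl group on the convex face, not on equilibration. The forward reaction therefore needs a weak acid and a short exposure.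

**Redox adjustment (15 ⇒ 14 ⇒ 13).** The four hydroxyls of 15 arise from a ketone (C7), a lactone carbonyl (C9'), a menthyl acetal (C9) and an aldol carbinol (C7'). LiAlH4 converts the first three in one operation and returns the menthol. The ketone in turn is a dithiane in 13. Nothing is simplified in skeleton; the gain is that 13 is the direct product of a three-component union.

**C7–C8 and C7'–C8' (13 ⇒ 4 + 10 + 5).** Both bonds are cut in one retrosynthetic step, which splits the core into a ring B dithiane 4, the four-carbon butenolide 10 and the ring C aldehyde 5. Against a stepwise cut, this uses the enolate formed by the first bond to make the second. Against cuts that form a ring in the same step, it places C8 and C8' trans on a five-membered ring, where the relationship is kinetically and thermodynamically secure. The forward reaction must add the dithiane anion 1,4 and anti to the acetal substituent, and must capture enolate 12 with the aldehyde before proton transfer.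

**Fragments (4 ⇒ 2 + 3; 2 ⇒ 1; 5 ⇒ 1; 10 ⇒ 7 + 8; 7 ⇒ 6).** Dithiane 4 comes from O-allylvanillin 2 and propane-1,3-dithiol 3, and aldehyde 5 from vanillin 1 by silylation. Butenolide 10 comes from 5-hydroxyfuranone 7 (photo-oxygenation of furfural 6) and (+)-menthol 8, with crystallisation selecting the (5S) epimer. The (+)-menthyl series is required because the (5S) acetal leads to (8S,8'S). Allyl on ring B and TIPS on ring C both survive organolithium, hydride and weak acid and are removed orthogonally.

## Roads not taken

**Alternative 1:** The cut is the C7''–O bond. The C7''-deoxy ether A1 would be esterified at its C9'' hydroxyl with phenylboronic acid and its ring A phenol oxidised with Ag2O to the para-quinone methide. The remaining B–OH would add to C7'' through a six-membered transition state to give the trans-dioxaborinane A2, and transesterification and pivalate removal would then give 26.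
- Merits: C7'' is set by substrate control from C8'' in a chair, no auxiliary is needed for it, and the fragile benzylic hydroxyl appears only at the very end, so it never has to survive a reduction or a base. In these respects the route is better than the chosen plan.
- Weak points: the quinone methide from A1 has a hydrogen on C8'' next to an aryloxy group and can tautomerise to the enol ether, erasing C8''. External water competes and adds without diastereoselectivity. Delivery of a boron-bound hydroxyl to a quinone methide is not an established reaction. A1 still needs its own asymmetric entry to C8'' and the whole core from elsewhere.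
- Comparison: the chosen plan sets against it a known C–C bond formation that creates C7'' and C8'' together and has a precedented fallback. The price is an auxiliary and one reductive step.

**Alternative 2:** The cut is C9'–C8' and C7–C8, with the ring B tetrahydrofuran closed in the same step. Fluoride would induce 1,3-elimination in the chloromethyl α-silylbenzyl ether A4 to give an aryl carbonyl ylide. This would add to the alkene of the γ-aryl butenolide A3 anti to its aryl group and give the bicyclic lactone A5, which needs reduction of the C9 carbonyl to CH2 and a protecting-group exchange to reach the core.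
- Merits: two C–C bonds and one ring form in a single step, with relay from one stereocentre. In ring-building economy this is better than the chosen key step, which closes no ring.
- Weak points: the γ-hydrogen of A3 is benzylic, allylic and next to the ring oxygen, so fluoride or any base can deprotonate it to the aromatic 2-oxidofuran and racemise the only controlling centre. The unsymmetrical ylide has to bond through its aryl-bearing carbon to C8 and place that aryl group exo, and neither regiochemistry nor exo/endo selectivity is assured. Deoxygenation of the lactone via a lactol and silane/Lewis acid would expose two para-oxygenated benzylic ethers to the conditions that scramble them. A3 needs its own asymmetric synthesis.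
- Comparison: the chosen plan sets against this a crystalline, configurationally stable acetal as the source of chirality, a recoverable controller and a reaction type known for exactly this lignan class, at the cost of two more steps to the bicycle.

**Alternative 3:** The cut is C8–C8' and C7'–O. Cp2TiCl (trivalent titanium) would open the epoxide of the cinnamyl ether A6 to a C8 radical with a titanium alkoxide on C9. The radical would cyclise 5-exo onto the alkene, and iodine would convert the benzylic titanium species at C7' into an electrophile captured by the C9 alkoxide. The product A7 is the same molecule as 17.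
- Merits: the protected core is reached in one step from an acyclic ether. The reaction type is known for racemic furofurans. The route to 17 would be several steps shorter than the chosen one, and here the alternative is clearly better in step economy.
- Weak points: three stereocentres hang on C7 of A6, a benzylic allylic ether para to an allyloxy group that can ionise under the Lewis acidic titanium and zinc salts, so any erosion propagates to the whole core. The cis relationship at C8/C8' and the exo placement at C7' rest on moderate radical and cation selectivities. Iodine meets an allyl ether and electron-rich arenes. A6 itself needs an enantioselective synthesis of a labile secondary ether.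
- Comparison: the chosen plan sets against the shorter route the fidelity of its stereochemical source. C8 and C8' are fixed trans on a lactone ring by a robust acetal centre, and the controller is bought, crystallised and recovered.

Key step: step 6

## Route

Assumption: the chelated (Z)-magnesium enolate of 23 is taken to react on the face remote from the benzyl group, as simple N-acyloxazolidinones do; if the aryloxy group reverses this sense, the (R)-auxiliary would be used in steps 11–13 with no other change.

Step 1
Reactants: 1 vanillin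
Product: 2 4-(allyloxy)-3-methoxybenzaldehyde
Conditions: allyl bromide, K2CO3, DMF, rt
Reagents that add atoms: allyl bromide, C=CCBr
Why: Williamson etherification of the phenoxide with a primary allylic bromide; the allyl ether survives organolithium, hydride and weak acid and is later removed under neutral catalysis by zerovalent palladium.

Step 2
Reactants: 2 4-(allyloxy)-3-methoxybenzaldehyde; 3 propane-1,3-dithiol
Product: 4 2-[4-(allyloxy)-3-methoxyphenyl]-1,3-dithiane
Conditions: BF3·OEt2 (cat.), CH2Cl2, 0 °C → rt
Reagents that add atoms: none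
Why: Lewis-acid-catalysed dithioacetalisation of an aryl aldehyde; it turns the formyl carbon (future C7) into a masked aroyl anion.

Step 3
Reactants: 1 vanillin
Product: 5 3-methoxy-4-(triisopropylsilyloxy)benzaldehyde
Conditions: TIPSCl, imidazole, DMF, rt
Reagents that add atoms: chlorotriisopropylsilane, CC(C)[Si](Cl)(C(C)C)C(C)C
Why: Imidazole-promoted silylation of the phenol; the bulky aryl silyl ether tolerates enolates, LiAlH4, weak acid and zerovalent palladium and falls only to fluoride. Compound 5 is used twice, as the source of C7' (step 6) and of C7'' (step 13).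

Step 4
Reactants: 6 furfural
Product: 7 5-hydroxyfuran-2(5H)-one (racemic hemiacetal)
Conditions: O2, hν, methylene blue (cat.), MeOH, rt
Reagents that add atoms: dioxygen, O=O
Why: Dye-sensitised singlet-oxygen [4+2] cycloaddition to the furan; methanol opens the endoperoxide with loss of the formyl carbon as methyl formate (known photo-oxygenation of furfural).

Step 5
Reactants: 7 5-hydroxyfuran-2(5H)-one; 8 (+)-menthol, (1S,2R,5S)
Product: 10 (5S)-5-[(1S,2R,5S)-menthyloxy]furan-2(5H)-one, via (5R)-acetal epimer 9 (not isolated)
Conditions: CSA (cat.), toluene, reflux, Dean–Stark; crystallisation from petroleum ether, −20 °C; mother liquor re-equilibrated with CSA and recycled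
Reagents that add atoms: none
Why: Acid-catalysed acetalisation gives both C5 epimers; the (5S) epimer of the (+)-menthyl series crystallises, as its mirror image does in the (−)-menthyl series, while acid interconverts 9 and 10 through the oxocarbenium ion so that the material is funnelled into 10. C5 is thus set by the menthol chirality and lattice selection.

Step 6
Reactants: 4 2-[4-(allyloxy)-3-methoxyphenyl]-1,3-dithiane; 10 (5S)-5-[(1S,2R,5S)-menthyloxy]furan-2(5H)-one; 5 3-methoxy-4-(triisopropylsilyloxy)benzaldehyde
Product: 13 (3R,4S,5S)-4-[2-(4-allyloxy-3-methoxyphenyl)-1,3-dithian-2-yl]-3-{hydroxy[3-methoxy-4-(triisopropylsilyloxy)phenyl]methyl}-5-[(1S,2R,5S)-menthyloxy]dihydrofuran-2(3H)-one (carbinol carbon as a mixture), via 2-lithio-1,3-dithiane 11 (not isolated), via lithium lactone enolate 12 (not isolated)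
Conditions: n-BuLi, THF, −78 → −30 °C; then 10, −78 °C; then 5, −78 °C; AcOH, −78 °C
Reagents that add atoms: none
Why: n-BuLi removes the proton between the two sulfur atoms of 4 to give 11, a soft aroyl-anion equivalent that adds 1,4 to butenolide 10 and forms C7–C8; the lithium enolate 12 so produced is trapped in the same flask by aldehyde 5 in an aldol addition that forms C7'–C8'. This is the known tandem conjugate addition–aldol of lithiated 2-aryl-1,3-dithianes on 5-menthyloxyfuran-2(5H)-ones; no ring is closed, and the lactone ring only carries the stereochemistry. C8 (lactone C4, S) is controlled by the (5S) acetal carbon, whose menthyloxy group shields its own face so that the bulky anion enters anti. C8' (lactone C3, R) is controlled by the new quaternary dithianyl carbon next to it, which forces the aldehyde onto the opposite face and gives the 3,4-trans lactone. The carbinol carbon C7' forms without control, which is acceptable because it is re-set through a cation in step 9. The step needs 1,4- over 1,2-addition, secured by the delocalised, hindered anion and the unhindered β-carbon. It also needs aldol capture before proton transfer, secured by a non-enolisable aldehyde and a cold acidic quench that prevents retro-aldol and retro-Michael reactions.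

Step 7
Reactants: 13 dithianyl lactone
Product: 14 (3R,4S,5S)-4-(4-allyloxy-3-methoxybenzoyl)-3-{hydroxy[3-methoxy-4-(triisopropylsilyloxy)phenyl]methyl}-5-[(1S,2R,5S)-menthyloxy]dihydrofuran-2(3H)-one
Conditions: PhI(O2CCF3)2, NaHCO3, MeCN/H2O (9:1), 0 °C
Reagents that add atoms: water, O
Why: Oxidative dithiane hydrolysis with trivalent iodine (sulfur activation, opening to the aryl-stabilised thionium ion, hydration, loss of the dithiol as its cyclic disulfide). A mercury-free reagent spares the allyl alkene, and bicarbonate protects the acetal and the benzylic carbinol; C8 cannot drift, because the all-trans lactone is the stable arrangement.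

Step 8
Reactants: 14 keto lactone
Product: 15 (2S,3S)-1-(4-allyloxy-3-methoxyphenyl)-2,3-bis(hydroxymethyl)-4-[3-methoxy-4-(triisopropylsilyloxy)phenyl]butane-1,4-diol (C1 and C4 as mixtures)
Conditions: LiAlH4, THF, 0 °C → rt; then Na2SO4·10H2O
Reagents that add atoms: none
Why: Hydride reduction of the ketone, of the lactone carbonyl and, after collapse of the hemiacetal alkoxide with loss of menthoxide, of the liberated C9 aldehyde. C8 and C8' are not touched, and the new C7 carbinol may form as a mixture.

Step 9
Reactants: 15 tetrol
Product: 17 (1R,3aS,4R,6aS)-1-(4-allyloxy-3-methoxyphenyl)-4-[3-methoxy-4-(triisopropylsilyloxy)phenyl]tetrahydro-1H,3H-furo[3,4-c]furan, via monocyclic tetrahydrofuran diol 16 (not isolated)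
Conditions: CSA (cat.), CH2Cl2, 4 Å molecular sieves, 0 °C → rt; Et3N quench when 15 is consumed
Reagents that add atoms: none
Why: Acid-catalysed dehydrative cycloetherification: each para-oxygenated benzylic carbinol ionises and the cation is captured by the primary hydroxyl of the other branch, the allyloxy-substituted side first. C7 and C7' are set by kinetic capture that places each aryl group on the convex face, whichever carbinol epimer is present. The acid is kept weak and the exposure short because the exo,endo isomer is close in energy.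

Step 10
Reactants: 17 allyl ether of the furofuran
Product: 18 4-{(1R,3aS,4R,6aS)-4-[3-methoxy-4-(triisopropylsilyloxy)phenyl]tetrahydro-1H,3H-furo[3,4-c]furan-1-yl}-2-methoxyphenol
Conditions: Pd(PPh3)4 (cat.), morpholine, THF, rt
Reagents that add atoms: none
Why: Tsuji–Trost deallylation: zerovalent palladium ionises the aryl allyl ether to a π-allyl complex that morpholine captures; the neutral medium spares the silyl ether and the benzylic ethers.

Step 11
Reactants: 19 (S)-4-benzyloxazolidin-2-one; 20 bromoacetyl bromide
Product: 22 (S)-4-benzyl-3-(bromoacetyl)oxazolidin-2-one, via lithium oxazolidinide 21 (not isolated)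
Conditions: n-BuLi, THF, −78 °C; then 20, −78 °C
Reagents that add atoms: none
Why: Standard N-acylation of a lithiated oxazolidinone with an acid bromide; attack at the acyl bromide is far faster than displacement of the alkyl bromide at −78 °C.

Step 12
Reactants: 18 phenol; 22 (S)-4-benzyl-3-(bromoacetyl)oxazolidin-2-one
Product: 23 (S)-4-benzyl-3-{[4-((1R,3aS,4R,6aS)-4-[3-methoxy-4-(triisopropylsilyloxy)phenyl]tetrahydro-1H,3H-furo[3,4-c]furan-1-yl)-2-methoxyphenoxy]acetyl}oxazolidin-2-one
Conditions: K2CO3, acetone, rt
Reagents that add atoms: none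
Why: Williamson O-alkylation of the phenoxide at the carbon next to the imide carbonyl, an activated SN2 site; dry carbonate in acetone leaves the imide and the aryl silyl ether intact.

Step 13
Reactants: 23 aryloxyacetyl imide; 5 3-methoxy-4-(triisopropylsilyloxy)benzaldehyde
Product: 24 (S)-4-benzyl-3-[(2R,3R)-2-(aryloxy)-3-[3-methoxy-4-(triisopropylsilyloxy)phenyl]-3-(trimethylsilyloxy)propanoyl]oxazolidin-2-one (aryloxy = the phenoxy group of 18)
Conditions: MgCl2 (cat.), Et3N, TMSCl, EtOAc, rt
Reagents that add atoms: chlorotrimethylsilane, C[Si](C)(C)Cl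
Why: Evans magnesium-halide-catalysed anti-aldol of an N-acyloxazolidinone with a non-enolisable aromatic aldehyde: soft enolisation gives the chelated (Z)-enolate, which meets the aldehyde through a boat-like transition state on the face away from the benzyl group, and TMSCl silylates the aldolate to release magnesium. C8'' and C7'' are set together as the anti (2R,3R) imide, which is the erythro (7''R,8''S) pattern after reduction; the amine-buffered medium does not ionise the furofuran.

Step 14
Reactants: 24 silylated aldol imide
Product: 25 (2S,3R)-2-(aryloxy)-3-[3-methoxy-4-(triisopropylsilyloxy)phenyl]-3-(trimethylsilyloxy)propan-1-ol (aryloxy as in 24)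
Conditions: LiBH4, H2O (1 equiv.), THF, 0 °C
Reagents that add atoms: none
Why: Reductive cleavage of the N-acyloxazolidinone at the exocyclic carbonyl gives the primary alcohol and returns auxiliary 19 without touching a stereocentre. Migration or partial loss of the trimethylsilyl group would be harmless, since step 15 removes every silyl group.

Step 15
Reactants: 25 tris-silyl ether
Product: 26 (1R,2S)-1-(4-hydroxy-3-methoxyphenyl)-2-{4-[(1R,3aS,4R,6aS)-4-(4-hydroxy-3-methoxyphenyl)tetrahydro-1H,3H-furo[3,4-c]furan-1-yl]-2-methoxyphenoxy}propane-1,3-diol (target)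
Conditions: TBAF, AcOH, THF, 0 °C → rt
Reagents that add atoms: none
Why: Fluoride cleaves the two aryl silyl ethers and the trimethylsilyl ether; acetic acid buffers the phenoxides so that the para-hydroxybenzyl alcohol of ring A does not go on to a quinone methide.

## Compound list

1 | vanillin | COc1cc(C=O)ccc1O | starting material
2 | 4-(allyloxy)-3-methoxybenzaldehyde | C=CCOc1ccc(C=O)cc1OC | intermediate
3 | propane-1,3-dithiol | SCCCS | starting material
4 | 2-[4-(allyloxy)-3-methoxyphenyl]-1,3-dithiane | C=CCOc1ccc(C2SCCCS2)cc1OC | intermediate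
5 | 3-methoxy-4-(triisopropylsilyloxy)benzaldehyde | COc1cc(C=O)ccc1O[Si](C(C)C)(C(C)C)C(C)C | intermediate
6 | furfural | O=Cc1ccco1 | starting material
7 | 5-hydroxyfuran-2(5H)-one (racemic) | O=C1C=CC(O)O1 | intermediate
8 | (+)-menthol, (1S,2R,5S) | C[C@H]1CC[C@@H]([C@H](C1)O)C(C)C | starting material
9 | (5R)-5-[(1S,2R,5S)-menthyloxy]furan-2(5H)-one | O=C1C=C[C@H](O[C@H]2C[C@@H](C)CC[C@@H]2C(C)C)O1 | intermediate
10 | (5S)-5-[(1S,2R,5S)-menthyloxy]furan-2(5H)-one | O=C1C=C[C@@H](O[C@H]2C[C@@H](C)CC[C@@H]2C(C)C)O1 | intermediate
11 | 2-[4-(allyloxy)-3-methoxyphenyl]-2-lithio-1,3-dithiane | [Li]C1(c2ccc(OCC=C)c(OC)c2)SCCCS1 | intermediate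
12 | lithium enolate of (4S,5S)-4-[2-(4-allyloxy-3-methoxyphenyl)-1,3-dithian-2-yl]-5-[(1S,2R,5S)-menthyloxy]dihydrofuran-2(3H)-one | [Li]OC1=C[C@H](C2(c3ccc(OCC=C)c(OC)c3)SCCCS2)[C@@H](O[C@H]2C[C@@H](C)CC[C@@H]2C(C)C)O1 | intermediate
13 | (3R,4S,5S)-4-[2-(4-allyloxy-3-methoxyphenyl)-1,3-dithian-2-yl]-3-{hydroxy[3-methoxy-4-(triisopropylsilyloxy)phenyl]methyl}-5-[(1S,2R,5S)-menthyloxy]dihydrofuran-2(3H)-one, carbinol carbon as a mixture | O=C1O[C@H](O[C@H]2C[C@@H](C)CC[C@@H]2C(C)C)[C@@H](C2(c3ccc(OCC=C)c(OC)c3)SCCCS2)[C@@H]1C(O)c1ccc(O[Si](C(C)C)(C(C)C)C(C)C)c(OC)c1 | intermediate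
14 | (3R,4S,5S)-4-(4-allyloxy-3-methoxybenzoyl)-3-{hydroxy[3-methoxy-4-(triisopropylsilyloxy)phenyl]methyl}-5-[(1S,2R,5S)-menthyloxy]dihydrofuran-2(3H)-one | O=C1O[C@H](O[C@H]2C[C@@H](C)CC[C@@H]2C(C)C)[C@@H](C(=O)c2ccc(OCC=C)c(OC)c2)[C@@H]1C(O)c1ccc(O[Si](C(C)C)(C(C)C)C(C)C)c(OC)c1 | intermediate
15 | (2S,3S)-1-(4-allyloxy-3-methoxyphenyl)-2,3-bis(hydroxymethyl)-4-[3-methoxy-4-(triisopropylsilyloxy)phenyl]butane-1,4-diol, C1 and C4 as mixtures | OC[C@@H](C(O)c1ccc(OCC=C)c(OC)c1)[C@@H](CO)C(O)c1ccc(O[Si](C(C)C)(C(C)C)C(C)C)c(OC)c1 | intermediate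
16 | [(2R,3S,4S)-2-(4-allyloxy-3-methoxyphenyl)-4-{hydroxy[3-methoxy-4-(triisopropylsilyloxy)phenyl]methyl}tetrahydrofuran-3-yl]methanol | C=CCOc1ccc([C@@H]2OC[C@@H](C(O)c3ccc(O[Si](C(C)C)(C(C)C)C(C)C)c(OC)c3)[C@H]2CO)cc1OC | intermediate
17 | (1R,3aS,4R,6aS)-1-(4-allyloxy-3-methoxyphenyl)-4-[3-methoxy-4-(triisopropylsilyloxy)phenyl]tetrahydro-1H,3H-furo[3,4-c]furan | C=CCOc1ccc([C@@H]2OC[C@@H]3[C@H]2CO[C@H]3c2ccc(O[Si](C(C)C)(C(C)C)C(C)C)c(OC)c2)cc1OC | intermediate
18 | 4-{(1R,3aS,4R,6aS)-4-[3-methoxy-4-(triisopropylsilyloxy)phenyl]tetrahydro-1H,3H-furo[3,4-c]furan-1-yl}-2-methoxyphenol | Oc1ccc([C@@H]2OC[C@@H]3[C@H]2CO[C@H]3c2ccc(O[Si](C(C)C)(C(C)C)C(C)C)c(OC)c2)cc1OC | intermediate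
19 | (S)-4-benzyloxazolidin-2-one | O=C1N[C@@H](Cc2ccccc2)CO1 | starting material
20 | bromoacetyl bromide | BrCC(Br)=O | starting material
21 | lithium salt (N-lithio) of (S)-4-benzyloxazolidin-2-one | [Li]N1[C@@H](Cc2ccccc2)COC1=O | intermediate
22 | (S)-4-benzyl-3-(bromoacetyl)oxazolidin-2-one | O=C1OC[C@H](Cc2ccccc2)N1C(=O)CBr | intermediate
23 | (S)-4-benzyl-3-(aryloxyacetyl)oxazolidin-2-one, aryloxy = phenoxy group of 18 | O=C1OC[C@H](Cc2ccccc2)N1C(=O)COc1ccc([C@@H]2OC[C@@H]3[C@H]2CO[C@H]3c2ccc(O[Si](C(C)C)(C(C)C)C(C)C)c(OC)c2)cc1OC | intermediate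
24 | (S)-4-benzyl-3-[(2R,3R)-2-(aryloxy)-3-[3-methoxy-4-(triisopropylsilyloxy)phenyl]-3-(trimethylsilyloxy)propanoyl]oxazolidin-2-one | O=C1OC[C@H](Cc2ccccc2)N1C(=O)[C@H](Oc1ccc([C@@H]2OC[C@@H]3[C@H]2CO[C@H]3c2ccc(O[Si](C(C)C)(C(C)C)C(C)C)c(OC)c2)cc1OC)[C@H](O[Si](C)(C)C)c1ccc(O[Si](C(C)C)(C(C)C)C(C)C)c(OC)c1 | intermediate
25 | (2S,3R)-2-(aryloxy)-3-[3-methoxy-4-(triisopropylsilyloxy)phenyl]-3-(trimethylsilyloxy)propan-1-ol | OC[C@H](Oc1ccc([C@@H]2OC[C@@H]3[C@H]2CO[C@H]3c2ccc(O[Si](C(C)C)(C(C)C)C(C)C)c(OC)c2)cc1OC)[C@H](O[Si](C)(C)C)c1ccc(O[Si](C(C)C)(C(C)C)C(C)C)c(OC)c1 | intermediate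
26 | (1R,2S)-1-(4-hydroxy-3-methoxyphenyl)-2-{4-[(1R,3aS,4R,6aS)-4-(4-hydroxy-3-methoxyphenyl)tetrahydro-1H,3H-furo[3,4-c]furan-1-yl]-2-methoxyphenoxy}propane-1,3-diol | COc1cc([C@@H](O)[C@H](CO)Oc2ccc([C@@H]3OC[C@@H]4[C@H]3CO[C@H]4c3ccc(O)c(OC)c3)cc2OC)ccc1O | target

## Step count and risks

Total: 15 steps. Longest linear sequence: 11 steps (steps 4, 5, 6, 7, 8, 9, 10, 12, 13, 14, 15 from furfural; the same length from vanillin through steps 1, 2 and 6).

Least certain steps:

**Step 6 (key step).** The most likely failure is incomplete capture of the hindered enolate 12 by the electron-rich aldehyde, so that proton transfer on quench or retro-aldol on warming returns the simple Michael adduct. A second concern is attack of n-BuLi on the allyl ether if metalation of 4 is slow. Fallback, from 4 and 10 back to 13: the Michael addition is quenched on its own to give (4S,5S)-4-[2-(4-allyloxy-3-methoxyphenyl)-1,3-dithian-2-yl]-5-[(1S,2R,5S)-menthyloxy]dihydrofuran-2(3H)-one F1. Its enolate is then regenerated separately with LiN(i-Pr)2 at −78 °C and combined with 5 under conditions chosen for the aldol alone (longer time, or transmetalation with ZnCl2), giving 13.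

**Step 7.** The β-hydroxy lactone may dehydrate or undergo retro-aldol under the acid released during unmasking, or the electron-rich rings may be oxidised. Fallback, from 13 back to 15, with the order of events changed: LiAlH4 first reduces 13 to (2S,3S)-2-[2-(4-allyloxy-3-methoxyphenyl)-1,3-dithian-2-yl]-3-{hydroxy[3-methoxy-4-(triisopropylsilyloxy)phenyl]methyl}butane-1,4-diol F2. The dithiane is then opened on this robust triol to give (2S,3S)-1-(4-allyloxy-3-methoxyphenyl)-4-hydroxy-2,3-bis(hydroxymethyl)-4-[3-methoxy-4-(triisopropylsilyloxy)phenyl]butan-1-one F3, held as its cyclic hemiketal, and NaBH4 reduces F3 to 15.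

**Step 9.** Exo selectivity may erode through repeated re-ionisation of the product, or material may leak irreversibly into aryltetralins by Friedel–Crafts capture of the cations. Fallback, from 13 back to 17, with the rings closed one at a time so that only one benzylic centre is open at any moment:
- The triol F2 described under step 7 is treated with weak acid. Only C7' can ionise, and the product is the 2,3-trans tetrahydrofuran {(2R,3S,4S)-4-[2-(4-allyloxy-3-methoxyphenyl)-1,3-dithian-2-yl]-2-[3-methoxy-4-(triisopropylsilyloxy)phenyl]tetrahydrofuran-3-yl}methanol F4, which is favoured both kinetically and thermodynamically.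
- Dithiane removal gives the ketone (4-allyloxy-3-methoxyphenyl){(3S,4S,5R)-4-(hydroxymethyl)-5-[3-methoxy-4-(triisopropylsilyloxy)phenyl]tetrahydrofuran-3-yl}methanone F5.
- NaBH4 gives the carbinol [(2R,3S,4S)-4-[(4-allyloxy-3-methoxyphenyl)(hydroxy)methyl]-2-[3-methoxy-4-(triisopropylsilyloxy)phenyl]tetrahydrofuran-3-yl]methanol F6.
- A brief acid treatment closes the second ring to 17.

**Step 12.** The phenoxide may attack the exocyclic imide carbonyl and transfer the bromoacetyl group instead of displacing bromide. Fallback, from 18 back to 23, with the ether made before the imide: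
- 18 is alkylated with allyl bromoacetate to give allyl 2-(aryloxy)acetate F7.
- Zerovalent palladium and morpholine release 2-(aryloxy)acetic acid F8.
- Pivaloyl chloride and Et3N convert F8 into the mixed pivalic anhydride F9, which acylates 19 in the presence of LiCl to give 23.

**Step 13.** The aryl ether and methoxy oxygens may compete with the imide carbonyl for magnesium and lower or reverse the facial selectivity. Addition to the electron-rich aldehyde may also be slow enough for the silylation to lose control of the anti selectivity. Fallback, from 18 to 26, using the boron syn-aldol followed by inversion at C7'':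
- (R)-4-benzyloxazolidin-2-one F10 is acylated as in step 11 to (R)-4-benzyl-3-(bromoacetyl)oxazolidin-2-one F11, and 18 is alkylated with it to the (R)-4-benzyl-3-(aryloxyacetyl)oxazolidin-2-one F12.
- Bu2BOTf, i-Pr2NEt and 5 give the syn aldol (R)-4-benzyl-3-[(2R,3S)-2-(aryloxy)-3-hydroxy-3-[3-methoxy-4-(triisopropylsilyloxy)phenyl]propanoyl]oxazolidin-2-one F13.
- Mitsunobu reaction with 4-nitrobenzoic acid inverts C7'' to the (2R,3R) 4-nitrobenzoate F14.
- LiBH4 removes auxiliary and ester to give (1R,2S)-2-(aryloxy)-1-[3-methoxy-4-(triisopropylsilyloxy)phenyl]propane-1,3-diol F15, and TBAF/AcOH converts F15 into 26.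

## Further compounds

F1 | step 6 | (4S,5S)-4-[2-(4-allyloxy-3-methoxyphenyl)-1,3-dithian-2-yl]-5-[(1S,2R,5S)-menthyloxy]dihydrofuran-2(3H)-one | O=C1O[C@H](O[C@H]2C[C@@H](C)CC[C@@H]2C(C)C)[C@@H](C2(c3ccc(OCC=C)c(OC)c3)SCCCS2)C1
F2 | step 7 | (2S,3S)-2-[2-(4-allyloxy-3-methoxyphenyl)-1,3-dithian-2-yl]-3-{hydroxy[3-methoxy-4-(triisopropylsilyloxy)phenyl]methyl}butane-1,4-diol | OC[C@@H](C1(c2ccc(OCC=C)c(OC)c2)SCCCS1)[C@@H](CO)C(O)c1ccc(O[Si](C(C)C)(C(C)C)C(C)C)c(OC)c1
F3 | step 7 | (2S,3S)-1-(4-allyloxy-3-methoxyphenyl)-4-hydroxy-2,3-bis(hydroxymethyl)-4-[3-methoxy-4-(triisopropylsilyloxy)phenyl]butan-1-one | OC[C@@H](C(=O)c1ccc(OCC=C)c(OC)c1)[C@@H](CO)C(O)c1ccc(O[Si](C(C)C)(C(C)C)C(C)C)c(OC)c1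
F4 | step 9 | {(2R,3S,4S)-4-[2-(4-allyloxy-3-methoxyphenyl)-1,3-dithian-2-yl]-2-[3-methoxy-4-(triisopropylsilyloxy)phenyl]tetrahydrofuran-3-yl}methanol | OC[C@@H]1[C@H](C2(c3ccc(OCC=C)c(OC)c3)SCCCS2)CO[C@H]1c1ccc(O[Si](C(C)C)(C(C)C)C(C)C)c(OC)c1
F5 | step 9 | (4-allyloxy-3-methoxyphenyl){(3S,4S,5R)-4-(hydroxymethyl)-5-[3-methoxy-4-(triisopropylsilyloxy)phenyl]tetrahydrofuran-3-yl}methanone | OC[C@@H]1[C@H](C(=O)c2ccc(OCC=C)c(OC)c2)CO[C@H]1c1ccc(O[Si](C(C)C)(C(C)C)C(C)C)c(OC)c1
F6 | step 9 | [(2R,3S,4S)-4-[(4-allyloxy-3-methoxyphenyl)(hydroxy)methyl]-2-[3-methoxy-4-(triisopropylsilyloxy)phenyl]tetrahydrofuran-3-yl]methanol | OC[C@@H]1[C@H](C(O)c2ccc(OCC=C)c(OC)c2)CO[C@H]1c1ccc(O[Si](C(C)C)(C(C)C)C(C)C)c(OC)c1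
F7 | step 12 | allyl 2-(aryloxy)acetate, aryloxy = phenoxy group of 18 | C=CCOC(=O)COc1ccc([C@@H]2OC[C@@H]3[C@H]2CO[C@H]3c2ccc(O[Si](C(C)C)(C(C)C)C(C)C)c(OC)c2)cc1OC
F8 | step 12 | 2-(aryloxy)acetic acid | OC(=O)COc1ccc([C@@H]2OC[C@@H]3[C@H]2CO[C@H]3c2ccc(O[Si](C(C)C)(C(C)C)C(C)C)c(OC)c2)cc1OC
F9 | step 12 | 2-(aryloxy)acetic pivalic anhydride | CC(C)(C)C(=O)OC(=O)COc1ccc([C@@H]2OC[C@@H]3[C@H]2CO[C@H]3c2ccc(O[Si](C(C)C)(C(C)C)C(C)C)c(OC)c2)cc1OC
F10 | step 13 | (R)-4-benzyloxazolidin-2-one | O=C1N[C@H](Cc2ccccc2)CO1
F11 | step 13 | (R)-4-benzyl-3-(bromoacetyl)oxazolidin-2-one | O=C1OC[C@@H](Cc2ccccc2)N1C(=O)CBr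
F12 | step 13 | (R)-4-benzyl-3-(aryloxyacetyl)oxazolidin-2-one | O=C1OC[C@@H](Cc2ccccc2)N1C(=O)COc1ccc([C@@H]2OC[C@@H]3[C@H]2CO[C@H]3c2ccc(O[Si](C(C)C)(C(C)C)C(C)C)c(OC)c2)cc1OC
F13 | step 13 | (R)-4-benzyl-3-[(2R,3S)-2-(aryloxy)-3-hydroxy-3-[3-methoxy-4-(triisopropylsilyloxy)phenyl]propanoyl]oxazolidin-2-one | O=C1OC[C@@H](Cc2ccccc2)N1C(=O)[C@H](Oc1ccc([C@@H]2OC[C@@H]3[C@H]2CO[C@H]3c2ccc(O[Si](C(C)C)(C(C)C)C(C)C)c(OC)c2)cc1OC)[C@@H](O)c1ccc(O[Si](C(C)C)(C(C)C)C(C)C)c(OC)c1
F14 | step 13 | (R)-4-benzyl-3-[(2R,3R)-2-(aryloxy)-3-[3-methoxy-4-(triisopropylsilyloxy)phenyl]-3-(4-nitrobenzoyloxy)propanoyl]oxazolidin-2-one | O=C1OC[C@@H](Cc2ccccc2)N1C(=O)[C@H](Oc1ccc([C@@H]2OC[C@@H]3[C@H]2CO[C@H]3c2ccc(O[Si](C(C)C)(C(C)C)C(C)C)c(OC)c2)cc1OC)[C@H](OC(=O)c1ccc(cc1)[N+](=O)[O-])c1ccc(O[Si](C(C)C)(C(C)C)C(C)C)c(OC)c1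
F15 | step 13 | (1R,2S)-2-(aryloxy)-1-[3-methoxy-4-(triisopropylsilyloxy)phenyl]propane-1,3-diol | OC[C@H](Oc1ccc([C@@H]2OC[C@@H]3[C@H]2CO[C@H]3c2ccc(O[Si](C(C)C)(C(C)C)C(C)C)c(OC)c2)cc1OC)[C@H](O)c1ccc(O[Si](C(C)C)(C(C)C)C(C)C)c(OC)c1
A1 | alternative 1 | (R)-2-(aryloxy)-3-(4-hydroxy-3-methoxyphenyl)propan-1-ol with ring C as pivalate (C7''-deoxy ether) | COc1cc(C[C@H](CO)Oc2ccc([C@@H]3OC[C@@H]4[C@H]3CO[C@H]4c3ccc(OC(=O)C(C)(C)C)c(OC)c3)cc2OC)ccc1O
A2 | alternative 1 | (4R,5S)-trans-4-(4-hydroxy-3-methoxyphenyl)-5-aryloxy-2-phenyl-1,3,2-dioxaborinane with ring C as pivalate | COc1cc([C@H]2OB(c3ccccc3)OC[C@@H]2Oc2ccc([C@@H]3OC[C@@H]4[C@H]3CO[C@H]4c3ccc(OC(=O)C(C)(C)C)c(OC)c3)cc2OC)ccc1O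
A3 | alternative 2 | (R)-5-[4-(benzyloxy)-3-methoxyphenyl]furan-2(5H)-one | O=C1C=C[C@H](c2ccc(OCc3ccccc3)c(OC)c2)O1
A4 | alternative 2 | chloromethyl [4-(allyloxy)-3-methoxyphenyl](trimethylsilyl)methyl ether | C=CCOc1ccc(C(OCCl)[Si](C)(C)C)cc1OC
A5 | alternative 2 | 2-(4-allyloxy-3-methoxyphenyl)-6-(4-benzyloxy-3-methoxyphenyl)-3,7-dioxabicyclo[3.3.0]octan-8-one with C9 as the lactone carbonyl | C=CCOc1ccc([C@@H]2OC[C@@H]3[C@H]2C(=O)O[C@H]3c2ccc(OCc3ccccc3)c(OC)c2)cc1OC
A6 | alternative 3 | 2-{(S)-[4-(allyloxy)-3-methoxyphenyl][(E)-3-(3-methoxy-4-triisopropylsilyloxyphenyl)allyloxy]methyl}oxirane | C=CCOc1ccc([C@H](OC/C=C/c2ccc(O[Si](C(C)C)(C(C)C)C(C)C)c(OC)c2)C2CO2)cc1OC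
A7 | alternative 3 | (1R,3aS,4R,6aS)-1-(4-allyloxy-3-methoxyphenyl)-4-[3-methoxy-4-(triisopropylsilyloxy)phenyl]tetrahydro-1H,3H-furo[3,4-c]furan (identical with 17) | C=CCOc1ccc([C@@H]2OC[C@@H]3[C@H]2CO[C@H]3c2ccc(O[Si](C(C)C)(C(C)C)C(C)C)c(OC)c2)cc1OC
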